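**Retrosynthetic overview**
- The epoxide comes last, by α-face epoxidation of the C8=C9 alkene of the 4-O-vanilloyl diol; the tertiary ester comes from isopropyl addition to a C4 ketone followed by acylation of the alkoxide in the same flask.
- The trans-fused β-hydroxy ketone (C5-H, C6-OH) comes from conjugate borylation/oxidation of a bicyclic dienone.
- The seven-membered ring comes from a rhodium-catalysed (5+2) ring expansion of a vinylcyclopropane with a silyl-capped propyne.
- The cyclopentanone and the cyclopropane are closed together by an enantioselective intramolecular cyclopropanation of an acyclic vinyl diazoketone, which sets the quaternary C1.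
- Ring order: five- and three-membered rings (one operation), then the seven-membered ring (cyclopropane consumed), then the epoxide.

Assumption: daucane numbering is used throughout (C1 angular-methyl carbon, C4 isopropyl carbinol, C5 ring-fusion CH, C6 carbinol, C8=C9 alkene, C10 CH2 next to C1), and the Rh2(DOSP)4 enantiomer is chosen to give (1R,5R)-8.

**Step 1**
Reactants: 1 5-methylhex-5-en-2-one
Product: 3 1-diazo-5-methylhex-5-en-2-one, via trifluoroacetyl diketone 2 (not isolated)
Conditions: LiN(SiMe3)2, THF, −78 °C; CF3CO2CH2CF3; then MsN3, Et3N, H2O, MeCN, rt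
Reagents that add atoms: 2,2,2-trifluoroethyl trifluoroacetate O=C(OCC(F)(F)F)C(F)(F)F (CF3CO group, carried in 2 only); methanesulfonyl azide CS(=O)(=O)N=[N+]=[N-]
Why: Danheiser detrifluoroacetylative diazo transfer, in which kinetic enolisation and trifluoroacetylation at the methyl group activate only that carbon for Regitz diazo transfer; no stereocentre is formed.

**Step 2**
Reactants: 3 1-diazo-5-methylhex-5-en-2-one; 4 acetaldehyde
Product: 7 3-diazo-7-methylocta-1,7-dien-4-one, via diazo aldol 5 (not isolated), via dichlorophosphate 6 (not isolated)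
Conditions: MeCHO (excess), DBU (cat.), CH2Cl2, 0 °C; then Et3N, POCl3, 0 °C; product kept cold and used at once
Reagents that add atoms: phosphoryl chloride O=P(Cl)(Cl)Cl (carried in 6 only)
Why: Base-catalysed aldol addition of the acyldiazomethane carbon to the aldehyde followed by POCl3/Et3N dehydration (Davies-type vinyldiazo synthesis) turns the diazo carbon into a vinyl-substituted carbene precursor, and the carbinol stereocentre of 5 is destroyed in the elimination.

**Step 3 (key step)**
Reactants: 7 3-diazo-7-methylocta-1,7-dien-4-one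
Product: 8 (1R,5R)-1-ethenyl-5-methylbicyclo[3.1.0]hexan-2-one
Conditions: Rh2(DOSP)4 (1 mol %, enantiomer chosen for the configuration of 8), 2,2-dimethylbutane, −40 → 0 °C, slow addition of 7
Reagents that add atoms: none
Why: Enantioselective intramolecular cyclopropanation of a dirhodium vinylcarbenoid onto the tethered 1,1-disubstituted alkene closes the cyclopentanone and the cyclopropane in one operation, the cis fusion being obligatory and the chiral carboxylate catalyst choosing the alkene face, which fixes the methyl-bearing quaternary carbon (C1) as R.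

**Step 4**
Reactants: 8 (1R,5R)-1-ethenyl-5-methylbicyclo[3.1.0]hexan-2-one; 9 trimethyl(prop-1-yn-1-yl)silane
Product: 11 (3aR)-3a,6-dimethyl-3,3a,4,7-tetrahydroazulen-1(2H)-one, via vinylsilane cycloadduct 10 (not isolated)
Conditions: 9 (2 equiv), [Rh(CO)2Cl]2 (5 mol %), ClCH2CH2Cl, 80 °C; then CF3CO2H, 0 °C
Reagents that add atoms: none
Why: Wender-type rhodium-catalysed intermolecular (5+2) cycloaddition of a vinylcyclopropane with an alkyne, in which the less substituted vinyl- and acyl-activated C5–C10 bond is cleaved and the bulky silyl-bearing alkyne carbon ends next to the former cyclopropane CH2 so that methyl sits on C8, followed by ipso-protodesilylation of the vinylsilane through the β-silyl cation, which leaves the C8=C9 alkene in place and C1 untouched.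

**Step 5**
Reactants: 11 (3aR)-3a,6-dimethyl-3,3a,4,7-tetrahydroazulen-1(2H)-one
Product: 13 (3aR,8S,8aS)-8-hydroxy-3a,6-dimethyl-3,3a,4,7,8,8a-hexahydroazulen-1(2H)-one, via β-boryl ketone 12 (not isolated)
Conditions: B2pin2, CuCl (5 mol %), NaOtBu (5 mol %), bis[2-(diphenylphosphino)phenyl] ether, MeOH, THF, 0 °C; then NaBO3·4H2O, THF/H2O, 0 °C → rt
Reagents that add atoms: bis(pinacolato)diboron CC1(C)OB(OC1(C)C)B1OC(C)(C)C(C)(C)O1 (boron carried in 12 only); sodium perborate [Na+].[Na+].O[B-]1(O)OO[B-](O)(O)OO1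
Why: Copper-catalysed conjugate borylation of the alkylidene cyclopentanone and perborate oxidation with retention at carbon, in which boryl copper adds to C6 and the enolate is protonated at C5 both from the face opposite the axial angular methyl (as in additions to 5-ene steroids), giving the trans ring fusion with 5-H and 6-OH both alpha.

**Step 6**
Reactants: 13 (3aR,8S,8aS)-8-hydroxy-3a,6-dimethyl-3,3a,4,7,8,8a-hexahydroazulen-1(2H)-one
Product: 14 (3aR,8S,8aS)-3a,6-dimethyl-8-[(triethylsilyl)oxy]-3,3a,4,7,8,8a-hexahydroazulen-1(2H)-one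
Conditions: Et3SiCl, imidazole, DMF, 0 °C → rt
Reagents that add atoms: chlorotriethylsilane CC[Si](Cl)(CC)CC
Why: Silyl ether protection of the secondary alcohol under mild imidazole conditions that do not epimerise C5, so that the tertiary alkoxide made later is the only oxygen that can be acylated.

**Step 7**
Reactants: 15 vanillic acid (4-hydroxy-3-methoxybenzoic acid)
Product: 16 tert-butyldimethylsilyl 4-[(tert-butyldimethylsilyl)oxy]-3-methoxybenzoate
Conditions: t-BuMe2SiCl (2.2 equiv), imidazole, DMF, rt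
Reagents that add atoms: tert-butyl(chloro)dimethylsilane CC(C)(C)[Si](C)(C)Cl
Why: Double silylation masks the phenol and activates the acid as a silyl ester in one operation.

**Step 8**
Reactants: 16 tert-butyldimethylsilyl 4-[(tert-butyldimethylsilyl)oxy]-3-methoxybenzoate
Product: 17 4-[(tert-butyldimethylsilyl)oxy]-3-methoxybenzoyl chloride
Conditions: (COCl)2, DMF (cat.), CH2Cl2, 0 °C → rt
Reagents that add atoms: oxalyl chloride ClC(=O)C(Cl)=O
Why: Wissner conversion of a silyl ester into the acid chloride with the Vilsmeier reagent under neutral conditions, which leaves the aryl silyl ether intact.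

**Step 9**
Reactants: 14 (3aR,8S,8aS)-3a,6-dimethyl-8-[(triethylsilyl)oxy]-3,3a,4,7,8,8a-hexahydroazulen-1(2H)-one; 17 4-[(tert-butyldimethylsilyl)oxy]-3-methoxybenzoyl chloride
Product: 19 (1R,3aR,8S,8aS)-3a,6-dimethyl-1-(propan-2-yl)-8-[(triethylsilyl)oxy]-1,2,3,3a,4,7,8,8a-octahydroazulen-1-yl 4-[(tert-butyldimethylsilyl)oxy]-3-methoxybenzoate, via chloromagnesium alkoxide 18 (not isolated)
Conditions: i-PrMgCl, LaCl3·2LiCl, THF, −78 °C; then 17, DMAP, −78 °C → rt
Reagents that add atoms: isopropylmagnesium chloride CC(C)[Mg]Cl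
Why: Lanthanum-promoted Grignard 1,2-addition (enolisation and reduction suppressed) from the alpha face, anti to the axial angular methyl of the trans-fused ketone, sets C4 as R (oxygen beta, isopropyl alpha), and the hindered tertiary alkoxide is esterified in the same flask by the acid chloride.

**Step 10**
Reactants: 19 (1R,3aR,8S,8aS)-3a,6-dimethyl-1-(propan-2-yl)-8-[(triethylsilyl)oxy]-1,2,3,3a,4,7,8,8a-octahydroazulen-1-yl 4-[(tert-butyldimethylsilyl)oxy]-3-methoxybenzoate
Product: 20 (1R,3aR,8S,8aS)-8-hydroxy-3a,6-dimethyl-1-(propan-2-yl)-1,2,3,3a,4,7,8,8a-octahydroazulen-1-yl 4-hydroxy-3-methoxybenzoate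
Conditions: Bu4NF, AcOH (1:1), THF, 0 °C → rt
Reagents that add atoms: none
Why: Acetic-acid-buffered fluoride desilylation removes the aryl and the secondary alkyl silyl ethers without generating a free alkoxide, so the tertiary ester neither migrates to O-6 nor hydrolyses.

**Step 11**
Reactants: 20 (1R,3aR,8S,8aS)-8-hydroxy-3a,6-dimethyl-1-(propan-2-yl)-1,2,3,3a,4,7,8,8a-octahydroazulen-1-yl 4-hydroxy-3-methoxybenzoate
Product: 21 (1R,4R,5S,6S,8R,9S)-8,9-epoxy-6-hydroxydaucan-4-yl 4-hydroxy-3-methoxybenzoate (target, daucane numbering)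
Conditions: m-CPBA (1.1 equiv), NaHCO3, CH2Cl2, 0 °C
Reagents that add atoms: 3-chloroperoxybenzoic acid OOC(=O)c1cccc(Cl)c1
Why: Prilezhaev epoxidation of the only alkene, delivered to the alpha face because the beta face is shielded by the angular methyl and the C4 ester while the homoallylic 6α-hydroxyl directs the peracid by hydrogen bonding (Henbest effect), giving the 8R,9S epoxide.

**Compound list**
1 | 5-methylhex-5-en-2-one | CC(=O)CCC(C)=C | starting material
2 | 1,1,1-trifluoro-7-methyloct-7-ene-2,4-dione | O=C(CC(=O)CCC(C)=C)C(F)(F)F | intermediate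
3 | 1-diazo-5-methylhex-5-en-2-one | [N-]=[N+]=CC(=O)CCC(C)=C | intermediate
4 | acetaldehyde | CC=O | starting material
5 | 3-diazo-2-hydroxy-7-methyloct-7-en-4-one (racemic) | CC(O)C(=[N+]=[N-])C(=O)CCC(C)=C | intermediate
6 | 3-diazo-7-methyl-4-oxooct-7-en-2-yl phosphorodichloridate (racemic) | CC(OP(=O)(Cl)Cl)C(=[N+]=[N-])C(=O)CCC(C)=C | intermediate
7 | 3-diazo-7-methylocta-1,7-dien-4-one | C=CC(=[N+]=[N-])C(=O)CCC(C)=C | intermediate
8 | (1R,5R)-1-ethenyl-5-methylbicyclo[3.1.0]hexan-2-one | O=C1CC[C@]2(C)C[C@]12C=C | intermediate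
9 | trimethyl(prop-1-yn-1-yl)silane | CC#C[Si](C)(C)C | starting material
10 | (3aR)-3a,6-dimethyl-5-(trimethylsilyl)-3,3a,4,7-tetrahydroazulen-1(2H)-one | O=C1CC[C@]2(C)CC([Si](C)(C)C)=C(C)CC=C12 | intermediate
11 | (3aR)-3a,6-dimethyl-3,3a,4,7-tetrahydroazulen-1(2H)-one | O=C1CC[C@]2(C)CC=C(C)CC=C12 | intermediate
12 | (3aR,8S,8aR)-3a,6-dimethyl-8-(4,4,5,5-tetramethyl-1,3,2-dioxaborolan-2-yl)-3,3a,4,7,8,8a-hexahydroazulen-1(2H)-one | O=C1CC[C@]2(C)CC=C(C)C[C@H](B3OC(C)(C)C(C)(C)O3)[C@@H]12 | intermediate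
13 | (3aR,8S,8aS)-8-hydroxy-3a,6-dimethyl-3,3a,4,7,8,8a-hexahydroazulen-1(2H)-one | O=C1CC[C@]2(C)CC=C(C)C[C@H](O)[C@@H]12 | intermediate
14 | (3aR,8S,8aS)-3a,6-dimethyl-8-[(triethylsilyl)oxy]-3,3a,4,7,8,8a-hexahydroazulen-1(2H)-one | O=C1CC[C@]2(C)CC=C(C)C[C@H](O[Si](CC)(CC)CC)[C@@H]12 | intermediate
15 | vanillic acid | COc1cc(C(=O)O)ccc1O | starting material
16 | tert-butyldimethylsilyl 4-[(tert-butyldimethylsilyl)oxy]-3-methoxybenzoate | COc1cc(C(=O)O[Si](C)(C)C(C)(C)C)ccc1O[Si](C)(C)C(C)(C)C | intermediate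
17 | 4-[(tert-butyldimethylsilyl)oxy]-3-methoxybenzoyl chloride | COc1cc(C(Cl)=O)ccc1O[Si](C)(C)C(C)(C)C | intermediate
18 | chloromagnesium (1R,3aR,8S,8aS)-3a,6-dimethyl-1-(propan-2-yl)-8-[(triethylsilyl)oxy]-1,2,3,3a,4,7,8,8a-octahydroazulen-1-olate | CC(C)[C@]1(O[Mg]Cl)CC[C@]2(C)CC=C(C)C[C@H](O[Si](CC)(CC)CC)[C@@H]12 | intermediate
19 | (1R,3aR,8S,8aS)-3a,6-dimethyl-1-(propan-2-yl)-8-[(triethylsilyl)oxy]-1,2,3,3a,4,7,8,8a-octahydroazulen-1-yl 4-[(tert-butyldimethylsilyl)oxy]-3-methoxybenzoate | CC(C)[C@]1(OC(=O)c2ccc(O[Si](C)(C)C(C)(C)C)c(OC)c2)CC[C@]2(C)CC=C(C)C[C@H](O[Si](CC)(CC)CC)[C@@H]12 | intermediate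
20 | (1R,3aR,8S,8aS)-8-hydroxy-3a,6-dimethyl-1-(propan-2-yl)-1,2,3,3a,4,7,8,8a-octahydroazulen-1-yl 4-hydroxy-3-methoxybenzoate | CC(C)[C@]1(OC(=O)c2ccc(O)c(OC)c2)CC[C@]2(C)CC=C(C)C[C@H](O)[C@@H]12 | intermediate
21 | (1R,4R,5S,6S,8R,9S)-8,9-epoxy-6-hydroxydaucan-4-yl 4-hydroxy-3-methoxybenzoate (daucane numbering) | COc1cc(C(=O)O[C@@]2(C(C)C)CC[C@]3(C)C[C@@H]4O[C@]4(C)C[C@H](O)[C@H]32)ccc1O | target

**Step count**
Total: 11 steps. Longest linear sequence: 9 steps (1–6, 9, 10, 11); steps 7 and 8 make the acid chloride.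

**Three steps most likely to fail**

Step 3. The unsubstituted vinyl diazoketone 7 may cyclise to a pyrazole before it is used, or the cyclopropanation may give low ee. The fallback sets out from 1 and uses a stable acceptor/acceptor diazo compound, building the vinyl group afterwards. NaH and dimethyl carbonate convert 1 into methyl 6-methyl-3-oxohept-6-enoate F1. Diazo transfer with 4-acetamidobenzenesulfonyl azide and Et3N gives methyl 2-diazo-6-methyl-3-oxohept-6-enoate F2. [Cu(MeCN)4]PF6 with a tert-butyl bisoxazoline ligand closes methyl (1R,5R)-5-methyl-2-oxobicyclo[3.1.0]hexane-1-carboxylate F3. LiAlH4 reduces both carbonyls to (1S,5R)-1-(hydroxymethyl)-5-methylbicyclo[3.1.0]hexan-2-ol F4, Swern oxidation gives (1S,5R)-5-methyl-2-oxobicyclo[3.1.0]hexane-1-carbaldehyde F5, and one equivalent of Ph3P=CH2 at −78 °C methylenates only the aldehyde, which comes back to the route at 8.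

Step 4. The acyl-substituted bicyclic vinylcyclopropane with an internal silylalkyne is outside the usual scope of the intermolecular (5+2), and the reactivity or regiochemistry may fail. The fallback sets out from 8 and makes the cycloaddition intramolecular through a temporary silicon tether. NaBH4 delivers hydride from the face opposite the cyclopropane to give (1R,2R,5R)-1-ethenyl-5-methylbicyclo[3.1.0]hexan-2-ol F6. Chlorodimethyl(prop-1-yn-1-yl)silane and imidazole give {[(1R,2R,5R)-1-ethenyl-5-methylbicyclo[3.1.0]hexan-2-yl]oxy}dimethyl(prop-1-yn-1-yl)silane F7. [Rh(CO)2Cl]2 in ClCH2CH2Cl then effects the tethered (5+2) to the silicon-bridged cycloadduct F8, with silicon on C9 and oxygen on C4. Bu4NF cleaves the Si–O and Si–C bonds to (1R,3aR)-3a,6-dimethyl-1,2,3,3a,4,7-hexahydroazulen-1-ol F9, and MnO2 oxidation of this allylic alcohol comes back to the route at 11.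

Step 5. Protonation of the enolate at C5 may give the cis-fused ketone, which could also be the thermodynamic epimer, and the skipped dienone 11 may isomerise under the basic conditions. The fallback sets out from 8 and fixes C5 and C6 by hydroboration of a non-conjugated diene. 1,2-Bis(trimethylsilyloxy)ethane with catalytic Me3SiOTf ketalises 8 to (1R,5R)-1-ethenyl-5-methylspiro[bicyclo[3.1.0]hexane-2,2'-[1,3]dioxolane] F10. The (5+2) with 9 under the step 4 conditions, without the acid treatment, gives the ethylene ketal of 10, F11. BH3·THF then attacks only the C5=C6 alkene (the silyl-capped alkene is tetrasubstituted) from the face opposite the angular methyl, and NaBO3·4H2O gives the ethylene ketal of the 5-trimethylsilyl analogue of 13, F12. Aqueous CF3CO2H removes the ketal and the silicon and comes back to the route at 13.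

**Further compounds**
F1 | step 3 | methyl 6-methyl-3-oxohept-6-enoate | COC(=O)CC(=O)CCC(C)=C
F2 | step 3 | methyl 2-diazo-6-methyl-3-oxohept-6-enoate | COC(=O)C(=[N+]=[N-])C(=O)CCC(C)=C
F3 | step 3 | methyl (1R,5R)-5-methyl-2-oxobicyclo[3.1.0]hexane-1-carboxylate | O=C1CC[C@]2(C)C[C@]12C(=O)OC
F4 | step 3 | (1S,5R)-1-(hydroxymethyl)-5-methylbicyclo[3.1.0]hexan-2-ol (both C2 epimers) | OC1CC[C@]2(C)C[C@]12CO
F5 | step 3 | (1S,5R)-5-methyl-2-oxobicyclo[3.1.0]hexane-1-carbaldehyde | O=C1CC[C@]2(C)C[C@]12C=O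
F6 | step 4 | (1R,2R,5R)-1-ethenyl-5-methylbicyclo[3.1.0]hexan-2-ol | O[C@@H]1CC[C@]2(C)C[C@]12C=C
F7 | step 4 | {[(1R,2R,5R)-1-ethenyl-5-methylbicyclo[3.1.0]hexan-2-yl]oxy}dimethyl(prop-1-yn-1-yl)silane | CC#C[Si](C)(C)O[C@@H]1CC[C@]2(C)C[C@]12C=C
F8 | step 4 | silicon-bridged (5+2) cycloadduct, dimethylsilylene linking O-4 and C-9 of the hydroazulene diene | C[Si]1(C)O[C@@H]2CC[C@]3(C)CC1=C(C)CC=C23
F9 | step 4 | (1R,3aR)-3a,6-dimethyl-1,2,3,3a,4,7-hexahydroazulen-1-ol | O[C@@H]1CC[C@]2(C)CC=C(C)CC=C12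
F10 | step 5 | (1R,5R)-1-ethenyl-5-methylspiro[bicyclo[3.1.0]hexane-2,2'-[1,3]dioxolane] | C13(OCCO3)CC[C@]2(C)C[C@]12C=C
F11 | step 5 | ethylene ketal of 10 | C13(OCCO3)CC[C@]2(C)CC([Si](C)(C)C)=C(C)CC=C12
F12 | step 5 | ethylene ketal of the 5-trimethylsilyl analogue of 13 | C13(OCCO3)CC[C@]2(C)CC([Si](C)(C)C)=C(C)C[C@H](O)[C@@H]12
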